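**Strategy**

The route cuts the C2–C1′ bond of the flavanone C ring instead of the O1–C2 bond of a chalcone. Everything else, including the hindered C6–O–C4‴ ether to the apigenin unit, is assembled first on an achiral chromone. Its A ring comes from 2,6-dimethoxyhydroquinone, which places O1 para to the ether oxygen and removes any 6/8 ambiguity. In the last step a rhodium/chiral-diene 1,4-addition of 4-hydroxyphenylboronic acid to C2 of the unprotected 5-hydroxychromone–apigenin ether attaches the B ring and sets C2 (S) under catalyst control. The flavone C2 is fully substituted and stays inert, and no later step can open the ring and racemise C2.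

Key step: step 7

Remark 1: 2,6-dimethoxybenzene-1,4-diol (5) is taken as purchasable; it is otherwise the dithionite reduction product of 2,6-dimethoxy-1,4-benzoquinone.

Remark 2: the sense of induction of the diene ligand is assigned by analogy with cyclic enones; it should be confirmed on the model 5-hydroxy-7-methoxychromone plus 11 (product: sakuranetin), and the antipodal diene used if the model shows the opposite sense.

**Route**

Step 1
Reactants: 1 1-[2,4-bis(benzyloxy)-6-hydroxyphenyl]ethan-1-one; 2 4-iodobenzaldehyde
Product: 3 (E)-1-[2,4-bis(benzyloxy)-6-hydroxyphenyl]-3-(4-iodophenyl)prop-2-en-1-one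
Conditions: KOH, EtOH/THF, rt
Reagents that add atoms: none
Why: Claisen–Schmidt aldol condensation, in which the enolate of the chelated 2′-hydroxyacetophenone adds to the non-enolisable aldehyde and E1cB dehydration should give the (E)-chalcone, while the benzyl ethers and the aryl iodide are inert to ethanolic hydroxide at room temperature.

Step 2
Reactants: 3 (E)-1-[2,4-bis(benzyloxy)-6-hydroxyphenyl]-3-(4-iodophenyl)prop-2-en-1-one
Product: 4 5,7-bis(benzyloxy)-2-(4-iodophenyl)-4H-chromen-4-one
Conditions: I2 (10 mol%), DMSO, 130 °C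
Reagents that add atoms: none
Why: Iodine-catalysed oxidative cyclisation in DMSO (oxa-Michael closure, α-iodination and loss of HI, with DMSO as terminal oxidant) should convert the 2′-hydroxychalcone, and any flavanone formed from it in step 1, into the flavone without touching the aryl iodide.

Step 3
Reactants: 5 2,6-dimethoxybenzene-1,4-diol
Product: 6 1-(2,5-dihydroxy-4,6-dimethoxyphenyl)ethan-1-one
Conditions: AcOH, BF3·OEt2, 80 °C; then H2O
Reagents that add atoms: acetic acid, CC(=O)O
Why: Friedel–Crafts (Nencki-type) C-acetylation, in which the two free ring positions are equivalent, lie ortho to the unhindered OH and para to a methoxy group, and the ortho-hydroxy ketone formed is deactivated towards a second acylation.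

Step 4
Reactants: 6 1-(2,5-dihydroxy-4,6-dimethoxyphenyl)ethan-1-one
Product: 8 6-hydroxy-5,7-dimethoxy-4H-chromen-4-one, via enaminone 7 (not isolated)
Conditions: DMF-DMA, toluene, 90 °C; then conc. HCl, CH2Cl2, rt
Reagents that add atoms: N,N-dimethylformamide dimethyl acetal, COC(OC)N(C)C
Why: Enaminone route to chromones, in which the methyl ketone condenses with the amide acetal and acid then promotes addition of the only ortho hydroxyl to the β-carbon with loss of dimethylamine, so that O1 necessarily ends up para to the free, hindered 6-OH.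

Step 5
Reactants: 4 5,7-bis(benzyloxy)-2-(4-iodophenyl)-4H-chromen-4-one; 8 6-hydroxy-5,7-dimethoxy-4H-chromen-4-one
Product: 9 5,7-bis(benzyloxy)-2-{4-[(5,7-dimethoxy-4-oxo-4H-chromen-6-yl)oxy]phenyl}-4H-chromen-4-one
Conditions: CuI (10 mol%), picolinic acid (20 mol%), K3PO4, DMSO, 90 °C, Ar
Reagents that add atoms: none
Why: Ullmann-type copper-catalysed O-arylation with picolinic acid as ligand, a system suited to di-ortho-substituted phenols; the aryl iodide is activated by the para pyranone, 8 carries the only free OH in the mixture, and anhydrous phosphate should leave both pyranone rings closed.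

Step 6
Reactants: 9 5,7-bis(benzyloxy)-2-{4-[(5,7-dimethoxy-4-oxo-4H-chromen-6-yl)oxy]phenyl}-4H-chromen-4-one
Product: 10 5,7-dihydroxy-2-{4-[(5-hydroxy-7-methoxy-4-oxo-4H-chromen-6-yl)oxy]phenyl}-4H-chromen-4-one
Conditions: BCl3 (8 equiv), pentamethylbenzene, CH2Cl2, −78 to 0 °C; then MeOH/H2O
Reagents that add atoms: none
Why: Boron trichloride dealkylation, in which chelation of boron between each C4=O and its peri oxygen drives cleavage of the chromone 5-OMe and the flavone 5-OBn and the remaining benzyl ether ionises with Friedel–Crafts capture of its cation by pentamethylbenzene, while the non-chelated 7-OMe and the diaryl ether should stay intact and no stereocenter is yet present.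

Step 7
Reactants: 10 5,7-dihydroxy-2-{4-[(5-hydroxy-7-methoxy-4-oxo-4H-chromen-6-yl)oxy]phenyl}-4H-chromen-4-one; 11 (4-hydroxyphenyl)boronic acid
Product: 12 (2S)-6-[4-(5,7-dihydroxy-4-oxo-4H-chromen-2-yl)phenoxy]-5-hydroxy-2-(4-hydroxyphenyl)-7-methoxy-2,3-dihydro-4H-chromen-4-one
Conditions: [RhCl((S,S)-Ph-bod*)]2 (3 mol% Rh; Ph-bod* = 2,5-diphenylbicyclo[2.2.2]octa-2,5-diene), 11 (3 equiv), aq. KOH (10 mol%), dioxane/H2O 10:1, 50 °C, Ar; then pH 5 buffer
Reagents that add atoms: none
Why: Hayashi–Miyaura cycle: boron-to-rhodium transmetalation at an Rh–O(H/Ar) species gives an aryl–Rh(diene*) complex, the chromone C2=C3 inserts syn into the Rh–aryl bond in the enantio-determining step, and the oxa-π-allyl rhodium enolate is protonated by water or a phenol to release the flavanone and regenerate Rh–O. The closest known reaction type is the Rh/chiral-diene asymmetric 1,4-addition of arylboronic acids to chromones to give 2-arylchroman-4-ones; no ring is closed, since the pyranone ring is already in place and only its C2=C3 bond is saturated. The single new stereocenter C2 is controlled by the C2-symmetric diene, which leaves one quadrant open for the bound enone so that the aryl group is delivered to the Re face of C2 (2S). The step needs site selectivity between two pyranones, secured because flavone C2 is fully substituted (aryl and O1) and should not insert into aryl–Rh under these conditions, whereas chromone C2 bears H. It also needs protonation of the rhodium enolate to outrun β-oxygen elimination to a ring-opened chalcone, which the neighbouring 5-OH and the other phenols favour, and the nearly neutral medium (catalytic base buffered by three phenols and the boronic acid) should keep the product from racemising by retro-oxa-Michael opening.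

**Compound list**

1 | 1-[2,4-bis(benzyloxy)-6-hydroxyphenyl]ethan-1-one | CC(=O)c1c(O)cc(OCc2ccccc2)cc1OCc1ccccc1 | starting material
2 | 4-iodobenzaldehyde | O=Cc1ccc(I)cc1 | starting material
3 | (E)-1-[2,4-bis(benzyloxy)-6-hydroxyphenyl]-3-(4-iodophenyl)prop-2-en-1-one | O=C(/C=C/c1ccc(I)cc1)c1c(O)cc(OCc2ccccc2)cc1OCc1ccccc1 | intermediate
4 | 5,7-bis(benzyloxy)-2-(4-iodophenyl)-4H-chromen-4-one | O=c1cc(-c2ccc(I)cc2)oc2cc(OCc3ccccc3)cc(OCc3ccccc3)c12 | intermediate
5 | 2,6-dimethoxybenzene-1,4-diol | COc1cc(O)cc(OC)c1O | starting material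
6 | 1-(2,5-dihydroxy-4,6-dimethoxyphenyl)ethan-1-one | CC(=O)c1c(O)cc(OC)c(O)c1OC | intermediate
7 | (E)-1-(2,5-dihydroxy-4,6-dimethoxyphenyl)-3-(dimethylamino)prop-2-en-1-one | CN(C)/C=C/C(=O)c1c(O)cc(OC)c(O)c1OC | intermediate
8 | 6-hydroxy-5,7-dimethoxy-4H-chromen-4-one | COc1cc2occc(=O)c2c(OC)c1O | intermediate
9 | 5,7-bis(benzyloxy)-2-{4-[(5,7-dimethoxy-4-oxo-4H-chromen-6-yl)oxy]phenyl}-4H-chromen-4-one | COc1cc2occc(=O)c2c(OC)c1Oc1ccc(-c2cc(=O)c3c(OCc4ccccc4)cc(OCc4ccccc4)cc3o2)cc1 | intermediate
10 | 5,7-dihydroxy-2-{4-[(5-hydroxy-7-methoxy-4-oxo-4H-chromen-6-yl)oxy]phenyl}-4H-chromen-4-one | COc1cc2occc(=O)c2c(O)c1Oc1ccc(-c2cc(=O)c3c(O)cc(O)cc3o2)cc1 | intermediate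
11 | (4-hydroxyphenyl)boronic acid | OB(O)c1ccc(O)cc1 | starting material
12 | (2S)-6-[4-(5,7-dihydroxy-4-oxo-4H-chromen-2-yl)phenoxy]-5-hydroxy-2-(4-hydroxyphenyl)-7-methoxy-2,3-dihydro-4H-chromen-4-one | COc1cc2c(c(O)c1Oc1ccc(-c3cc(=O)c4c(O)cc(O)cc4o3)cc1)C(=O)C[C@@H](c1ccc(O)cc1)O2 | target

**Summary**

Total step count: 7
Longest linear sequence: 5 steps (1, 2, 5, 6, 7; the branch 3, 4 joins at step 5 and is equally long)

**Steps most likely to fail**

Step 7. The two 5-hydroxy-4-oxo sites and the acidic flavone 7-OH may bind rhodium as O,O-chelates or phenoxides and slow transmetalation, so that protodeboronation of 11 wins; prolonged heating may also erode the configuration by retro-oxa-Michael opening. The fallback forms the C2–aryl bond before the phenols are unmasked. It sets out from 9, which has no chelating or acidic OH. The same Rh/(S,S)-diene addition with (4-(benzyloxy)phenyl)boronic acid (OB(O)c1ccc(OCc2ccccc2)cc1) in toluene/H2O should give (2S)-2-[4-(benzyloxy)phenyl]-6-{4-[5,7-bis(benzyloxy)-4-oxo-4H-chromen-2-yl]phenoxy}-5,7-dimethoxychroman-4-one F1. BCl3/pentamethylbenzene in CH2Cl2, held between −78 and −20 °C to spare C2, should then remove the three benzyl groups and the chelated 5-O-methyl group, and the fallback comes back to the route at 12.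

Step 5. C–O bond formation at the di-ortho-substituted phenoxide may be slow, with competing hydrodeiodination of 4, copper-mediated oxidation of the electron-rich phenol 8, or base-induced opening of its pyranone ring. The fallback is a metal-free arylation through an iodine(III) reagent and sets out from 4. Oxidation with mCPBA/TsOH·H2O in CH2Cl2/CF3CH2OH followed by ligand exchange with 1,3,5-trimethoxybenzene should give {4-[5,7-bis(benzyloxy)-4-oxo-4H-chromen-2-yl]phenyl}(2,4,6-trimethoxyphenyl)iodonium 4-methylbenzenesulfonate F2. The potassium phenoxide of 8 (t-BuOK, THF, 0 °C to rt) should then take up the more electron-poor aryl group by ligand coupling, a process little affected by ortho substituents on the phenol, and the fallback comes back at 9.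

Step 6. Over-dealkylation (loss of the 7-O-methyl group next to the ether oxygen) or C-benzylation of the phloroglucinol-type flavone A ring by benzyl cations that escape the scavenger may occur. The fallback splits the dealkylation into a chelation-only cleavage and a final hydrogenolysis, so that no free benzyl cation and no strong Lewis acid is involved. It sets out from 9. MgI2·OEt2 (toluene/Et2O, 60 °C) should cleave only the two peri groups to give 7-(benzyloxy)-5-hydroxy-2-{4-[(5-hydroxy-7-methoxy-4-oxo-4H-chromen-6-yl)oxy]phenyl}-4H-chromen-4-one F3. The Rh/diene addition with (4-(benzyloxy)phenyl)boronic acid should then give (2S)-2-[4-(benzyloxy)phenyl]-6-{4-[7-(benzyloxy)-5-hydroxy-4-oxo-4H-chromen-2-yl]phenoxy}-5-hydroxy-7-methoxychroman-4-one F4. H2 (1 atm), Pd/C, EtOAc/MeOH, rt should remove both benzyl groups under neutral conditions, and the fallback comes back at 12.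

**Further compounds**

F1 | step 7 | (2S)-2-[4-(benzyloxy)phenyl]-6-{4-[5,7-bis(benzyloxy)-4-oxo-4H-chromen-2-yl]phenoxy}-5,7-dimethoxychroman-4-one | COc1cc2c(c(OC)c1Oc1ccc(-c3cc(=O)c4c(OCc5ccccc5)cc(OCc5ccccc5)cc4o3)cc1)C(=O)C[C@@H](c1ccc(OCc3ccccc3)cc1)O2
F2 | step 5 | {4-[5,7-bis(benzyloxy)-4-oxo-4H-chromen-2-yl]phenyl}(2,4,6-trimethoxyphenyl)iodonium 4-methylbenzenesulfonate | COc1cc(OC)c([I+]c2ccc(-c3cc(=O)c4c(OCc5ccccc5)cc(OCc5ccccc5)cc4o3)cc2)c(OC)c1.Cc1ccc(S(=O)(=O)[O-])cc1
F3 | step 6 | 7-(benzyloxy)-5-hydroxy-2-{4-[(5-hydroxy-7-methoxy-4-oxo-4H-chromen-6-yl)oxy]phenyl}-4H-chromen-4-one | COc1cc2occc(=O)c2c(O)c1Oc1ccc(-c2cc(=O)c3c(O)cc(OCc4ccccc4)cc3o2)cc1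
F4 | step 6 | (2S)-2-[4-(benzyloxy)phenyl]-6-{4-[7-(benzyloxy)-5-hydroxy-4-oxo-4H-chromen-2-yl]phenoxy}-5-hydroxy-7-methoxychroman-4-one | COc1cc2c(c(O)c1Oc1ccc(-c3cc(=O)c4c(O)cc(OCc5ccccc5)cc4o3)cc1)C(=O)C[C@@H](c1ccc(OCc3ccccc3)cc1)O2
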